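**Plan**

Numbering of each naphthalene: OH on C1 and C8, acetyl on C2, methyl on C3, biaryl bond C7–C7'.

1. Retrosynthesis: after the four O–CH3 bonds, the cuts are C8–C8a and C5–C4a in both halves, so each outer ring (C4a–C5–C6–C7–C8–C8a) falls into an aryne (C4a≡C8a of the acetyl-bearing ring) and a diene.
2. Enabling feature: in each outer ring the run C5–C6–C7–C8, with oxygen on C8 and the C7–C7' bond on C7, is the C6–C5–C4–C3 diene of a 3-methoxy-2-pyranone dimerised through C4, so the biaryl bond and both C8 oxygens come with the diene.
3. Forward: the acetyl-bearing ring is bought as orcacetophenone and converted into an ortho-silyl aryl triflate (steps 1–6); 3-hydroxy-2-pyranone is brominated, methylated and homocoupled to the 4,4'-bipyranone (steps 7–9).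
4. Both outer benzene rings then arise together in one twofold aryne [4+2]/CO2-extrusion step (step 10), and BBr3 frees the four phenols (step 11).
5. Stereochemistry: none to set; the only stereocentre on the route (the carbinol carbon of 4–10) is racemic and is erased in step 6.

Key step: step 10

Assumption: the target SMILES has no stereodescriptor and the C7–C7' axis is flanked only by OH and H, so stypandrol is treated as achiral with a freely rotating axis; "single enantiomer" therefore imposes no stereochemical task.

**Route**

Step 1
Reactants: 1 orcacetophenone, 1-(2,4-dihydroxy-6-methylphenyl)ethan-1-one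
Product: 2 4-acetyl-3-hydroxy-5-methylphenyl isopropylcarbamate
Conditions: i-PrNCO (1.05 equiv), Et3N (cat.), THF, 0 °C → rt
Reagents that add atoms: isopropyl isocyanate, CC(C)N=C=O
Why: Base-catalysed addition of a phenol to an isocyanate (carbamoylation), in which the 2-OH is held in a strong hydrogen bond to the acetyl carbonyl so that only the free, more acidic 4-OH should add.

Step 2
Reactants: 2 4-acetyl-3-hydroxy-5-methylphenyl isopropylcarbamate
Product: 3 4-acetyl-3-methoxy-5-methylphenyl isopropylcarbamate
Conditions: MeOH, PPh3, DIAD, THF, 0 °C → rt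
Reagents that add atoms: methanol, CO
Why: Mitsunobu etherification of the chelated phenol with methanol under neutral conditions, preferred to MeI/carbonate because a basic medium could expel the para-acyl phenoxide from the N–H carbamate by E1cB and scramble the two oxygens.

Step 3
Reactants: 3 4-acetyl-3-methoxy-5-methylphenyl isopropylcarbamate
Product: 4 rac-4-(1-hydroxyethyl)-3-methoxy-5-methylphenyl isopropylcarbamate
Conditions: NaBH4, MeOH–THF, 0 °C → rt
Reagents that add atoms: none
Why: Borohydride reduction of a ketone that is twisted out of conjugation by its two ortho substituents and therefore still electrophilic, the aryl carbamate being inert at this temperature; the carbinol centre is deliberately racemic because it only keeps a carbonyl group away from butyllithium and is erased in step 6.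

Step 4
Reactants: 4 rac-4-(1-hydroxyethyl)-3-methoxy-5-methylphenyl isopropylcarbamate
Product: 8 rac-4-(1-hydroxyethyl)-3-methoxy-5-methyl-2-(trimethylsilyl)phenyl isopropylcarbamate, via bis-silylated carbamate 5 (not isolated), via ring-lithiated carbamate 6 (not isolated), via tris-silylated carbamate 7 (not isolated)
Conditions: TMSOTf (2.2 equiv), TMEDA, Et2O, 0 °C → rt; n-BuLi (3.5 equiv, two of them consumed by TMEDA·HOTf), TMEDA, −78 °C; TMSCl, −78 °C → rt; aq. NaHSO4
Reagents that add atoms: chlorotrimethylsilane, C[Si](C)(C)Cl
Why: Directed ortho-metalation of an O-aryl N-isopropylcarbamate protected in situ as its N-silyl derivative (the alcohol is silylated in the same operation), in which the proton between the carbamate and methoxy groups is activated by both directing groups and should be removed in preference to H-5, the aryllithium is trapped by TMSCl, and the labile N–Si and O–Si bonds are hydrolysed on work-up.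

Step 5
Reactants: 8 rac-4-(1-hydroxyethyl)-3-methoxy-5-methyl-2-(trimethylsilyl)phenyl isopropylcarbamate
Product: 10 rac-4-(1-hydroxyethyl)-3-methoxy-5-methyl-2-(trimethylsilyl)phenyl trifluoromethanesulfonate, via phenol 9 (not isolated)
Conditions: DBU, Et2NH, MeCN, 40 °C; then PhNTf2, rt
Reagents that add atoms: N-phenylbis(trifluoromethanesulfonimide), O=S(=O)(N(c1ccccc1)S(=O)(=O)C(F)(F)F)C(F)(F)F
Why: Base-induced E1cB cleavage of the N-monosubstituted aryl carbamate (the isocyanate is scavenged by diethylamine) frees the phenoxide without acid, which would endanger the electron-rich aryl–silicon bond, and PhNTf2 then triflates the phenoxide while leaving the aliphatic alcohol alone.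

Step 6
Reactants: 10 rac-4-(1-hydroxyethyl)-3-methoxy-5-methyl-2-(trimethylsilyl)phenyl trifluoromethanesulfonate
Product: 11 4-acetyl-3-methoxy-5-methyl-2-(trimethylsilyl)phenyl trifluoromethanesulfonate
Conditions: Dess–Martin periodinane, CH2Cl2, rt
Reagents that add atoms: none
Why: Dess–Martin oxidation of the secondary benzylic alcohol to the methyl ketone under near-neutral, fluoride-free conditions that should leave the aryl–SiMe3 and triflate groups untouched.

Step 7
Reactants: 12 3-hydroxy-2H-pyran-2-one
Product: 13 4-bromo-3-hydroxy-2H-pyran-2-one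
Conditions: NBS (1.0 equiv), i-Pr2NH (cat.), CH2Cl2, 0 °C
Reagents that add atoms: N-bromosuccinimide, O=C1CCC(=O)N1Br
Why: Electrophilic bromination of the enol, in which C4 is the carbon beta to the enolic oxygen and the only position ortho to the OH group, and amine-catalysed delivery of bromine from NBS favours that ortho position and should stop at the monobromide.

Step 8
Reactants: 13 4-bromo-3-hydroxy-2H-pyran-2-one
Product: 14 4-bromo-3-methoxy-2H-pyran-2-one
Conditions: MeI, K2CO3, acetone, rt
Reagents that add atoms: iodomethane, CI
Why: Williamson-type O-methylation of the acidic enol with a mild carbonate base, conditions under which the pyranone lactone and the vinylic bromide should be stable.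

Step 9
Reactants: 14 4-bromo-3-methoxy-2H-pyran-2-one (2 equiv)
Product: 16 3,3'-dimethoxy-2H,2'H-[4,4'-bipyran]-2,2'-dione, via stannylpyranone 15 (not isolated)
Conditions: Me3SnSnMe3 (0.55 equiv), Pd(PPh3)4 (cat.), 1,4-dioxane, 100 °C
Reagents that add atoms: none
Why: Stille–Kelly reductive homocoupling, in which Pd(0) inserts into the activated beta-bromo enoate C–Br bond, hexamethylditin converts half of the material into stannane 15 and Stille coupling with the remaining bromide forms the C4–C4' bond under neutral conditions that spare the lactones.

Step 10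
Reactants: 11 4-acetyl-3-methoxy-5-methyl-2-(trimethylsilyl)phenyl trifluoromethanesulfonate (3 equiv), 16 3,3'-dimethoxy-2H,2'H-[4,4'-bipyran]-2,2'-dione
Product: 21 stypandrol tetramethyl ether, via aryne 17 (not isolated), via first bridged lactone 18 (not isolated), via naphthylpyranone 19 (not isolated), via second bridged lactone 20 (not isolated)
Conditions: CsF (7 equiv), MeCN, 60 °C, slow addition of 11
Reagents that add atoms: none
Why: Fluoride attacks the silicon of 11 and loss of triflate gives aryne 17, which adds across C3 and C6 of one pyranone ring of 16 in a concerted, asynchronous [4+2] cycloaddition to bridged lactone 18; retro-[4+2] loss of CO2 gives naphthylpyranone 19, and a second aryne repeats the sequence through 20. The closest known reaction type is the Diels–Alder reaction of arynes with 2-pyranones followed by decarboxylative aromatisation to naphthalenes. Each new benzene ring (C4a–C5–C6–C7–C8–C8a) closes by intermolecular [4+2] annulation that forms C8–C8a and C5–C4a, and it becomes aromatic when the O–C(=O) bridge leaves as CO2. No stereocentre is created in 21, since the bridgehead centres of 18 and 20 vanish on extrusion and the biaryl axis is not configurationally stable. The step needs one orientation, pyranone C3 (future C8) bonding to the aryne carbon next to the methoxy group, and this should be secured by matched polarisation: the inductively withdrawing 3-methoxy group distorts the aryne so that the carbon remote from it is the electrophilic and unhindered terminus, while the methoxy and lactone carbonyl groups on C3 make the unsubstituted C6 the nucleophilic terminus of the pyranone, so the leading bond should be C5–C4a and the lagging bond joins the two oxygen-flanked carbons. An excess of 11 added slowly keeps the aryne concentration low and should carry the more hindered second annulation to completion.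

Step 11
Reactants: 21 stypandrol tetramethyl ether
Product: 22 stypandrol
Conditions: BBr3 (10 equiv), CH2Cl2, −78 °C → rt; MeOH, then H2O
Reagents that add atoms: none
Why: Lewis-acid ether cleavage with BBr3, in which each aryl methyl ether is complexed and demethylated by bromide (the ethers ortho to the acetyl groups and their peri neighbours are assisted by chelation) and aqueous work-up hydrolyses the aryl borates to the four phenols without touching the ketones.

**Compound list**

1 | orcacetophenone, 1-(2,4-dihydroxy-6-methylphenyl)ethan-1-one | CC(=O)c1c(C)cc(O)cc1O | starting material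
2 | 4-acetyl-3-hydroxy-5-methylphenyl isopropylcarbamate | CC(=O)c1c(C)cc(OC(=O)NC(C)C)cc1O | intermediate
3 | 4-acetyl-3-methoxy-5-methylphenyl isopropylcarbamate | CC(=O)c1c(C)cc(OC(=O)NC(C)C)cc1OC | intermediate
4 | rac-4-(1-hydroxyethyl)-3-methoxy-5-methylphenyl isopropylcarbamate | CC(O)c1c(C)cc(OC(=O)NC(C)C)cc1OC | intermediate
5 | rac-3-methoxy-5-methyl-4-[1-(trimethylsilyloxy)ethyl]phenyl N-isopropyl-N-(trimethylsilyl)carbamate | CC(O[Si](C)(C)C)c1c(C)cc(OC(=O)N(C(C)C)[Si](C)(C)C)cc1OC | intermediate (not isolated)
6 | 2-lithio derivative of 5, lithium on the ring carbon between the carbamate and methoxy groups (racemic) | CC(O[Si](C)(C)C)c1c(C)cc(OC(=O)N(C(C)C)[Si](C)(C)C)c([Li])c1OC | intermediate (not isolated)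
7 | 2-(trimethylsilyl) derivative of 5 (racemic) | CC(O[Si](C)(C)C)c1c(C)cc(OC(=O)N(C(C)C)[Si](C)(C)C)c([Si](C)(C)C)c1OC | intermediate (not isolated)
8 | rac-4-(1-hydroxyethyl)-3-methoxy-5-methyl-2-(trimethylsilyl)phenyl isopropylcarbamate | CC(O)c1c(C)cc(OC(=O)NC(C)C)c([Si](C)(C)C)c1OC | intermediate
9 | rac-4-(1-hydroxyethyl)-3-methoxy-5-methyl-2-(trimethylsilyl)phenol | CC(O)c1c(C)cc(O)c([Si](C)(C)C)c1OC | intermediate (not isolated)
10 | rac-4-(1-hydroxyethyl)-3-methoxy-5-methyl-2-(trimethylsilyl)phenyl trifluoromethanesulfonate | CC(O)c1c(C)cc(OS(=O)(=O)C(F)(F)F)c([Si](C)(C)C)c1OC | intermediate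
11 | 4-acetyl-3-methoxy-5-methyl-2-(trimethylsilyl)phenyl trifluoromethanesulfonate | CC(=O)c1c(C)cc(OS(=O)(=O)C(F)(F)F)c([Si](C)(C)C)c1OC | intermediate
12 | 3-hydroxy-2H-pyran-2-one | O=c1occcc1O | starting material
13 | 4-bromo-3-hydroxy-2H-pyran-2-one | O=c1occc(Br)c1O | intermediate
14 | 4-bromo-3-methoxy-2H-pyran-2-one | COc1c(Br)ccoc1=O | intermediate
15 | 3-methoxy-4-(trimethylstannyl)-2H-pyran-2-one | COc1c([Sn](C)(C)C)ccoc1=O | intermediate (not isolated)
16 | 3,3'-dimethoxy-2H,2'H-[4,4'-bipyran]-2,2'-dione | COc1c(-c2ccoc(=O)c2OC)ccoc1=O | intermediate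
17 | 1-(3,4-didehydro-2-methoxy-6-methylphenyl)ethan-1-one (4-acetyl-3-methoxy-5-methylbenzyne) | CC(=O)C1=C(OC)C#CC=C1C | intermediate (not isolated)
18 | first bridged lactone (racemic): benzo-fused 2-oxabicyclo[2.2.2]octa-5,7-dien-3-one; the OMe-bearing bridgehead (former pyranone C3) is bonded to the arene carbon next to OMe, the CH bridgehead (former C6) to the arene carbon next to H, and the alkene bridge carries the remaining 3-methoxy-2-oxo-2H-pyran-4-yl group | O=C1OC2C=C(c3ccoc(=O)c3OC)C1(OC)c1c(OC)c(C(C)=O)c(C)cc12 | intermediate (not isolated)
19 | 4-(7-acetyl-1,8-dimethoxy-6-methylnaphthalen-2-yl)-3-methoxy-2H-pyran-2-one | CC(=O)c1c(C)cc2ccc(-c3ccoc(=O)c3OC)c(OC)c2c1OC | intermediate (not isolated)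
20 | second bridged lactone (racemic): as 18, with the alkene bridge carrying the 7-acetyl-1,8-dimethoxy-6-methylnaphthalen-2-yl group | O=C1OC2C=C(c3ccc4cc(C)c(C(C)=O)c(OC)c4c3OC)C1(OC)c1c(OC)c(C(C)=O)c(C)cc12 | intermediate (not isolated)
21 | stypandrol tetramethyl ether, 1,1'-(1,1',8,8'-tetramethoxy-6,6'-dimethyl-[2,2'-binaphthalene]-7,7'-diyl)di(ethan-1-one) | CC(=O)c1c(C)cc2ccc(-c3ccc4cc(C)c(C(C)=O)c(OC)c4c3OC)c(OC)c2c1OC | intermediate
22 | stypandrol, 1,1'-(1,1',8,8'-tetrahydroxy-6,6'-dimethyl-[2,2'-binaphthalene]-7,7'-diyl)di(ethan-1-one) | CC(=O)c1c(C)cc2ccc(-c3ccc4cc(C)c(C(C)=O)c(O)c4c3O)c(O)c2c1O | target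

**Step count**

Total: 11 steps. Longest linear sequence: 8 steps (steps 1–6, 10 and 11, from 1); the pyranone branch contributes steps 7–9.

**Steps most likely to fail**

Step 10. The second annulation may stall because the remaining pyranone ring of 19 is shielded by the ortho-methoxynaphthyl group while the aryne is consumed by self-reaction. Wrong-way addition in either event would also give regioisomeric binaphthyls that are hard to separate at the dimer stage. The fallback moves the cycloaddition one stage earlier in the pyranone series. It sets out from 14 and 11: the unhindered bromopyranone 14, which has the same polarisation, is treated with 11 and CsF in MeCN at 60 °C and should give, after loss of CO2, 1-(7-bromo-1,8-dimethoxy-3-methylnaphthalen-2-yl)ethan-1-one F1, from which a regioisomer can be removed at the monomer stage. Nickel(0)-mediated reductive homocoupling of F1 (Ni(cod)2, 2,2'-bipyridine, DMF, 60 °C) then forms the C7–C7' bond and the route is rejoined at 21.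

Step 4. Butyllithium may attack the labile O–SiMe3 group or metalate the benzylic position, so that ring lithiation is incomplete or misdirected. The fallback replaces the in situ protection by a robust, separately installed silyl ether. It sets out from 4: TBSCl and imidazole in DMF should give rac-4-[1-(tert-butyldimethylsilyloxy)ethyl]-3-methoxy-5-methylphenyl isopropylcarbamate F2. The same lithiation protocol (TBSOTf/TMEDA for the N–H; n-BuLi/TMEDA, −78 °C; TMSCl; aq. NaHSO4) should give the 2-(trimethylsilyl) compound rac-4-[1-(tert-butyldimethylsilyloxy)ethyl]-3-methoxy-5-methyl-2-(trimethylsilyl)phenyl isopropylcarbamate F3. DBU/Et2NH followed by PhNTf2 should give rac-4-[1-(tert-butyldimethylsilyloxy)ethyl]-3-methoxy-5-methyl-2-(trimethylsilyl)phenyl trifluoromethanesulfonate F4. Mild acid methanolysis (CSA, MeOH, rt) removes the TBS group and the route is rejoined at 10.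

Step 9. The stannane formed in situ may protodestannylate or couple only slowly with the ortho-methoxy bromide, leaving reduced pyranone and unreacted bromide. The fallback replaces the one-pot tin-mediated dimerisation by a stepwise union of two separately prepared partners. It sets out from 14: Miyaura borylation (B2pin2, KOAc, PdCl2(dppf), dioxane, 80 °C) should give 3-methoxy-4-(4,4,5,5-tetramethyl-1,3,2-dioxaborolan-2-yl)-2H-pyran-2-one F5, which is isolated. Suzuki coupling of F5 with a second equivalent of 14 under anhydrous conditions (Pd(PPh3)4, CsF, DME, 80 °C, chosen to protect the lactones) rejoins the route at 16.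

**Further compounds**

F1 | step 10 | 1-(7-bromo-1,8-dimethoxy-3-methylnaphthalen-2-yl)ethan-1-one | CC(=O)c1c(C)cc2ccc(Br)c(OC)c2c1OC
F2 | step 4 | rac-4-[1-(tert-butyldimethylsilyloxy)ethyl]-3-methoxy-5-methylphenyl isopropylcarbamate | CC(O[Si](C)(C)C(C)(C)C)c1c(C)cc(OC(=O)NC(C)C)cc1OC
F3 | step 4 | rac-4-[1-(tert-butyldimethylsilyloxy)ethyl]-3-methoxy-5-methyl-2-(trimethylsilyl)phenyl isopropylcarbamate | CC(O[Si](C)(C)C(C)(C)C)c1c(C)cc(OC(=O)NC(C)C)c([Si](C)(C)C)c1OC
F4 | step 4 | rac-4-[1-(tert-butyldimethylsilyloxy)ethyl]-3-methoxy-5-methyl-2-(trimethylsilyl)phenyl trifluoromethanesulfonate | CC(O[Si](C)(C)C(C)(C)C)c1c(C)cc(OS(=O)(=O)C(F)(F)F)c([Si](C)(C)C)c1OC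
F5 | step 9 | 3-methoxy-4-(4,4,5,5-tetramethyl-1,3,2-dioxaborolan-2-yl)-2H-pyran-2-one | COc1c(B2OC(C)(C)C(C)(C)O2)ccoc1=O
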